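The route rests on cutting the α,β-unsaturated δ-lactone (ring C) at its O–C(=O) and C=C bonds. On the spiro carbon of the cyclohexene (ring B) sit both the O-bearing CMe2 carbon and the vinyl CH of that lactone, so the C(=O)–CH= unit is a two-carbon insert between a tertiary OH and a CHO. One operation with Ph3P=C=C=O acylates the carbinol and olefinates the aldehyde, closing the spirolactone. Its precursor is an enantiopure 4-oxocyclohex-2-ene carrying CMe2OH and CHO on the quaternary carbon, made by an asymmetric Robinson annulation. Ring A and the spiro furandione (ring D) follow by alkylation, cross-coupling and a cation cyclisation.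

Key step: step 11

Ring labels used below: A = carbocycle with the exocyclic methylene and the carboxyl group; B = cyclohexene; C = spiro δ-lactone; D = spiro furan-2,4-dione.

Assumption: the sense of induction of the chiral catalysts in steps 5 and 16 is settled by the first experiment, and the enantiomeric (pseudoenantiomeric) catalyst that the stated (R) centre requires is taken. The carbinol carbons made in steps 6 and 12 are carried as epimer mixtures, which converge in steps 8 and 23.

Step 1
Reactants: 1 propane-1,3-diol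
Product: 2 3-[(4-methoxybenzyl)oxy]propan-1-ol
Conditions: NaH (1 equiv), 4-methoxybenzyl chloride (1 equiv), Bu4NI (cat.), THF/DMF, 0 °C to rt; diol in threefold excess
Reagents that add atoms: 4-methoxybenzyl chloride, COc1ccc(CCl)cc1
Why: Williamson etherification of the mono-alkoxide of a symmetrical diol held in excess should stop at the mono-ether.

Step 2
Reactants: 2 3-[(4-methoxybenzyl)oxy]propan-1-ol
Product: 3 3-[(4-methoxybenzyl)oxy]propanal
Conditions: TEMPO (10 mol%), PhI(OAc)2, CH2Cl2, rt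
Reagents that add atoms: none
Why: The oxoammonium cycle of the TEMPO/PhI(OAc)2 oxidation stops at the aldehyde and is free of base, so the β-alkoxy aldehyde should not eliminate.

Step 3
Reactants: 3 3-[(4-methoxybenzyl)oxy]propanal
Product: 4 5-[(4-methoxybenzyl)oxy]pent-1-en-3-ol (racemic)
Conditions: CH2=CHMgBr, THF, −78 °C
Reagents that add atoms: vinylmagnesium bromide, C=C[Mg]Br
Why: Grignard 1,2-addition to the aldehyde at low temperature gives the racemic vinyl carbinol, whose stereocentre is removed in the next step.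

Step 4
Reactants: 4 5-[(4-methoxybenzyl)oxy]pent-1-en-3-ol
Product: 5 5-[(4-methoxybenzyl)oxy]pent-1-en-3-one
Conditions: DMP, CH2Cl2, 0 °C to rt
Reagents that add atoms: none
Why: Dess–Martin oxidation of the secondary allylic alcohol under neutral conditions should give the vinyl ketone, which is used at once because it polymerises and can lose the ether by β-elimination.

Step 5
Reactants: 5 5-[(4-methoxybenzyl)oxy]pent-1-en-3-one, 6 ethyl 2-acetylpent-4-enoate
Product: 8 ethyl (1R)-3-{[(4-methoxybenzyl)oxy]methyl}-2-methyl-4-oxo-1-(prop-2-en-1-yl)cyclohex-2-ene-1-carboxylate, via Michael adduct 7 (not isolated)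
Conditions: 9-O-(9-phenanthryl)cupreine or 9-O-(9-phenanthryl)cupreidine (10 mol%, pseudoenantiomer that gives 1R in 8), CH2Cl2, −20 °C to rt; then pyrrolidine (0.3 equiv), AcOH (0.3 equiv), 40 °C
Reagents that add atoms: none
Why: Bifunctional cinchona catalysis (quinuclidine base, 6′-OH hydrogen-bond donor) of the Michael addition of the α-substituted β-keto ester to the vinyl ketone should set the quaternary (R) centre by catalyst control, and pyrrolidine/AcOH then drives the enamine aldol condensation of the side-chain ketone onto the acetyl group, completing a Robinson annulation under conditions mild enough to limit β-elimination of the PMB-oxy group.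

Step 6
Reactants: 8 ethyl (1R)-3-{[(4-methoxybenzyl)oxy]methyl}-2-methyl-4-oxo-1-(prop-2-en-1-yl)cyclohex-2-ene-1-carboxylate
Product: 9 ethyl (1R)-4-hydroxy-3-{[(4-methoxybenzyl)oxy]methyl}-2-methyl-1-(prop-2-en-1-yl)cyclohex-2-ene-1-carboxylate (both C4 epimers)
Conditions: NaBH4, CeCl3·7H2O, MeOH, −20 °C
Reagents that add atoms: none
Why: Luche reduction delivers hydride 1,2 to the enone carbonyl and spares the ester; the new carbinol carbon forms as an epimer mixture that is oxidised back in step 8.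

Step 7
Reactants: 9 ethyl (1R)-4-hydroxy-3-{[(4-methoxybenzyl)oxy]methyl}-2-methyl-1-(prop-2-en-1-yl)cyclohex-2-ene-1-carboxylate
Product: 10 (4R)-4-(2-hydroxypropan-2-yl)-2-{[(4-methoxybenzyl)oxy]methyl}-3-methyl-4-(prop-2-en-1-yl)cyclohex-2-en-1-ol (both C1 epimers)
Conditions: MeLi (5 equiv), CeCl3 (anhydrous, 5 equiv), THF, −78 to 0 °C
Reagents that add atoms: methyllithium, [Li]C
Why: Two methyl groups add to the neopentyl ester (the free hydroxyl rides through as its alkoxide), and CeCl3 lowers the basicity of the reagent so that the intermediate methyl ketone is attacked and not enolised.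

Step 8
Reactants: 10 (4R)-4-(2-hydroxypropan-2-yl)-2-{[(4-methoxybenzyl)oxy]methyl}-3-methyl-4-(prop-2-en-1-yl)cyclohex-2-en-1-ol
Product: 11 (4R)-4-(2-hydroxypropan-2-yl)-2-{[(4-methoxybenzyl)oxy]methyl}-3-methyl-4-(prop-2-en-1-yl)cyclohex-2-en-1-one
Conditions: MnO2 (activated, excess), CH2Cl2, rt
Reagents that add atoms: none
Why: MnO2 oxidises the allylic secondary alcohol selectively and cannot touch the tertiary carbinol, which restores the enone.

Step 9
Reactants: 11 (4R)-4-(2-hydroxypropan-2-yl)-2-{[(4-methoxybenzyl)oxy]methyl}-3-methyl-4-(prop-2-en-1-yl)cyclohex-2-en-1-one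
Product: 12 (4R)-4-(2-hydroxypropan-2-yl)-2-{[(4-methoxybenzyl)oxy]methyl}-3-methyl-4-[(1E)-prop-1-en-1-yl]cyclohex-2-en-1-one
Conditions: RuHCl(CO)(PPh3)3 (5 mol%), toluene, 80 °C
Reagents that add atoms: none
Why: Ruthenium hydride catalysed alkene isomerisation (hydrometalation, β-hydride elimination) moves the terminal double bond one position to the more stable, mainly E, propenyl group and stops there because the next carbon is quaternary.

Step 10
Reactants: 12 (4R)-4-(2-hydroxypropan-2-yl)-2-{[(4-methoxybenzyl)oxy]methyl}-3-methyl-4-[(1E)-prop-1-en-1-yl]cyclohex-2-en-1-one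
Product: 14 (1R)-1-(2-hydroxypropan-2-yl)-3-{[(4-methoxybenzyl)oxy]methyl}-2-methyl-4-oxocyclohex-2-ene-1-carbaldehyde, via vicinal diol 13 (not isolated)
Conditions: OsO4 (2 mol%), NaIO4 (4 equiv), 2,6-lutidine, dioxane/H2O 3:1, rt
Reagents that add atoms: osmium tetroxide, O=[Os](=O)(=O)=O; sodium periodate, [Na+].[O-]I(=O)(=O)=O
Why: Lemieux–Johnson cleavage: OsO4 dihydroxylates the electron-rich disubstituted alkene (the tetrasubstituted enone alkene is inert), periodate cleaves diol 13 to the aldehyde, and 2,6-lutidine buffers the medium so that the β-hydroxy aldehyde and the PMB ether survive.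

Step 11
Reactants: 14 (1R)-1-(2-hydroxypropan-2-yl)-3-{[(4-methoxybenzyl)oxy]methyl}-2-methyl-4-oxocyclohex-2-ene-1-carbaldehyde, 15 (triphenylphosphoranylidene)ketene
Product: 17 (6R)-8-{[(4-methoxybenzyl)oxy]methyl}-1,1,7-trimethyl-2-oxaspiro[5.5]undeca-4,7-diene-3,9-dione, via ester ylide 16 (not isolated)
Conditions: Ph3P=C=C=O (1.3 equiv), toluene, 100 °C
Reagents that add atoms: none
Why: The tertiary carbinol adds its O–H across the C=C of the cumulated ylide (proton transfer, then collapse of the ion pair) to give the ester-stabilised ylide 16, whose carbanion carbon attacks the neighbouring formyl group; the oxaphosphetane then loses Ph3PO and leaves the ring-held cis enoate. The closest precedent is the known lactone annulation of hydroxy carbonyl compounds with this ylide (butenolides from α-hydroxy ketones, 5,6-dihydropyran-2-ones from β-hydroxy aldehydes and ketones), a tandem addition–Wittig lactonisation. The six-membered lactone closes by 6-exo-trig attack of the ylide carbon on the aldehyde carbon, the C=O being exocyclic to the forming ring. No stereocentre is made, and the quaternary (R) carbon carries no hydrogen and cannot epimerise. Chemoselectivity for the aldehyde over the ring B enone carbonyl follows from reach: only the formyl carbon lies within a six-membered transition state, the ketone would demand a bridged ring, and the aldehyde is also the more electrophilic carbonyl. Neutral, aprotic conditions and the non-enolisable aldehyde are meant to keep retro-aldol loss of acetone behind the acylation.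

Step 12
Reactants: 17 (6R)-8-{[(4-methoxybenzyl)oxy]methyl}-1,1,7-trimethyl-2-oxaspiro[5.5]undeca-4,7-diene-3,9-dione
Product: 18 (6R)-9-hydroxy-8-{[(4-methoxybenzyl)oxy]methyl}-1,1,7,9-tetramethyl-2-oxaspiro[5.5]undeca-4,7-dien-3-one (both C9 epimers)
Conditions: MeLi (1.5 equiv), CeCl3 (anhydrous, 1.6 equiv), THF, −78 °C
Reagents that add atoms: methyllithium, [Li]C
Why: The organocerium reagent adds 1,2 to the ketone far faster than to the unsaturated lactone at −78 °C; the tertiary carbinol forms as an epimer mixture, which is irrelevant because this carbon is ionised in step 23.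

Step 13
Reactants: 18 (6R)-9-hydroxy-8-{[(4-methoxybenzyl)oxy]methyl}-1,1,7,9-tetramethyl-2-oxaspiro[5.5]undeca-4,7-dien-3-one
Product: 19 (6R)-8-{[(4-methoxybenzyl)oxy]methyl}-1,1,7,9-tetramethyl-9-[(triethylsilyl)oxy]-2-oxaspiro[5.5]undeca-4,7-dien-3-one
Conditions: Et3SiOTf, 2,6-lutidine, CH2Cl2, −78 to 0 °C
Reagents that add atoms: triethylsilyl triflate, CC[Si](CC)(CC)OS(=O)(=O)C(F)(F)F
Why: Silylation with the silyl triflate and a hindered base caps the tertiary allylic alcohol, which protects it from the bases used later and turns it into the leaving group for step 23.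

Step 14
Reactants: 19 (6R)-8-{[(4-methoxybenzyl)oxy]methyl}-1,1,7,9-tetramethyl-9-[(triethylsilyl)oxy]-2-oxaspiro[5.5]undeca-4,7-dien-3-one
Product: 20 (6R)-8-(hydroxymethyl)-1,1,7,9-tetramethyl-9-[(triethylsilyl)oxy]-2-oxaspiro[5.5]undeca-4,7-dien-3-one
Conditions: DDQ, CH2Cl2/pH 7 phosphate buffer 10:1, 0 °C
Reagents that add atoms: none
Why: DDQ oxidises the electron-rich benzylic ether to an oxocarbenium ion that water hydrolyses, a neutral PMB removal that leaves the silyl ether, the lactone and the alkenes alone.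

Step 15
Reactants: 20 (6R)-8-(hydroxymethyl)-1,1,7,9-tetramethyl-9-[(triethylsilyl)oxy]-2-oxaspiro[5.5]undeca-4,7-dien-3-one
Product: 21 (6R)-8-(bromomethyl)-1,1,7,9-tetramethyl-9-[(triethylsilyl)oxy]-2-oxaspiro[5.5]undeca-4,7-dien-3-one
Conditions: CBr4, PPh3, 2,6-lutidine (cat.), CH2Cl2, −20 °C
Reagents that add atoms: tetrabromomethane, BrC(Br)(Br)Br
Why: Appel reaction: the alkoxyphosphonium ion of the primary allylic alcohol is displaced by bromide (SN2), while the tertiary silyl ether cannot be activated.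

Step 16
Reactants: 21 (6R)-8-(bromomethyl)-1,1,7,9-tetramethyl-9-[(triethylsilyl)oxy]-2-oxaspiro[5.5]undeca-4,7-dien-3-one, 22 tert-butyl 2-methyl-3-oxobutanoate
Product: 23 tert-butyl (2R)-2-methyl-3-oxo-2-({(6R)-1,1,7,9-tetramethyl-3-oxo-9-[(triethylsilyl)oxy]-2-oxaspiro[5.5]undeca-4,7-dien-8-yl}methyl)butanoate
Conditions: 3,3′-bis(3,4,5-trifluorophenyl) N-spiro bis(binaphthyl)ammonium bromide (3 mol%), CsOH·H2O (solid), toluene, −40 °C
Reagents that add atoms: none
Why: Chiral phase-transfer alkylation of a tert-butyl β-keto ester: the ion pair of the enolate with the C2-symmetric ammonium cation shields one enolate face, so SN2 attack on the allylic bromide should give the (2R) quaternary centre by catalyst control (the remote spiro centre has no say), and the minor epimer would be a separable diastereomer.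

Step 17
Reactants: 23 tert-butyl (2R)-2-methyl-3-oxo-2-({(6R)-1,1,7,9-tetramethyl-3-oxo-9-[(triethylsilyl)oxy]-2-oxaspiro[5.5]undeca-4,7-dien-8-yl}methyl)butanoate
Product: 25 tert-butyl (2R)-2-methyl-2-({(6R)-1,1,7,9-tetramethyl-3-oxo-9-[(triethylsilyl)oxy]-2-oxaspiro[5.5]undeca-4,7-dien-8-yl}methyl)-3-{[(trifluoromethyl)sulfonyl]oxy}but-3-enoate, via potassium enolate 24 (not isolated)
Conditions: KN(SiMe3)2, THF, −78 °C; then PhNTf2, −78 to −20 °C
Reagents that add atoms: N-phenylbis(trifluoromethanesulfonimide), FC(F)(F)S(=O)(=O)N(c1ccccc1)S(=O)(=O)C(F)(F)F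
Why: The acetyl methyl group is the only enolisable position (the other α carbon is quaternary), so kinetic deprotonation and O-sulfonylation should give the terminal enol triflate.

Step 18
Reactants: 26 methyl (R)-lactate, 15 (triphenylphosphoranylidene)ketene
Product: 28 (5R)-4-methoxy-5-methylfuran-2(5H)-one, via lactate ester ylide 27 (not isolated)
Conditions: toluene, reflux; PhCO2H (10 mol%)
Reagents that add atoms: none
Why: The lactate hydroxyl adds to the cumulated ylide and the resulting ester ylide 27 olefinates the neighbouring ester carbonyl in a five-membered intramolecular Wittig reaction, a known route to 4-alkoxybutenolides (tetronates) from α-hydroxy esters that does not touch the stereocentre.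

Step 19
Reactants: 28 (5R)-4-methoxy-5-methylfuran-2(5H)-one
Product: 29 (5R)-3-bromo-4-methoxy-5-methylfuran-2(5H)-one
Conditions: NBS, MeCN, rt
Reagents that add atoms: N-bromosuccinimide, O=C1CCC(=O)N1Br
Why: The β-methoxy enoate is nucleophilic at C3, so electrophilic bromination (addition, then loss of a proton) should give the 3-bromide.

Step 20
Reactants: 29 (5R)-3-bromo-4-methoxy-5-methylfuran-2(5H)-one
Product: 30 (5R)-4-methoxy-5-methyl-3-(trimethylstannyl)furan-2(5H)-one
Conditions: Me3SnSnMe3, Pd(PPh3)4 (5 mol%), toluene, 100 °C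
Reagents that add atoms: hexamethylditin, C[Sn](C)(C)[Sn](C)(C)C
Why: Palladium-catalysed stannylation of the vinyl bromide with the distannane (oxidative addition, Sn–Sn transmetalation, reductive elimination) gives the vinylstannane under neutral conditions.

Step 21
Reactants: 25 tert-butyl (2R)-2-methyl-2-({(6R)-1,1,7,9-tetramethyl-3-oxo-9-[(triethylsilyl)oxy]-2-oxaspiro[5.5]undeca-4,7-dien-8-yl}methyl)-3-{[(trifluoromethyl)sulfonyl]oxy}but-3-enoate, 30 (5R)-4-methoxy-5-methyl-3-(trimethylstannyl)furan-2(5H)-one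
Product: 31 tert-butyl (2R)-3-[(5R)-4-methoxy-5-methyl-2-oxo-2,5-dihydrofuran-3-yl]-2-methyl-2-({(6R)-1,1,7,9-tetramethyl-3-oxo-9-[(triethylsilyl)oxy]-2-oxaspiro[5.5]undeca-4,7-dien-8-yl}methyl)but-3-enoate
Conditions: Pd(PPh3)4 (10 mol%), CuCl, LiCl, DMSO, 60 °C
Reagents that add atoms: none
Why: Stille coupling of the hindered vinyl triflate with the vinylstannane, with CuCl/LiCl to speed the transmetalation of congested partners, forms the diene C–C bond under neutral conditions that the silyl ether, both lactones and the tert-butyl ester tolerate.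

Step 22
Reactants: 31 tert-butyl (2R)-3-[(5R)-4-methoxy-5-methyl-2-oxo-2,5-dihydrofuran-3-yl]-2-methyl-2-({(6R)-1,1,7,9-tetramethyl-3-oxo-9-[(triethylsilyl)oxy]-2-oxaspiro[5.5]undeca-4,7-dien-8-yl}methyl)but-3-enoate
Product: 32 tert-butyl (2R)-3-[(5R)-4-hydroxy-5-methyl-2-oxo-2,5-dihydrofuran-3-yl]-2-methyl-2-({(6R)-1,1,7,9-tetramethyl-3-oxo-9-[(triethylsilyl)oxy]-2-oxaspiro[5.5]undeca-4,7-dien-8-yl}methyl)but-3-enoate
Conditions: LiCl, DMSO, 60 °C; cold dilute HCl work-up; used at once
Reagents that add atoms: none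
Why: Chloride demethylates the vinylogous carbonate by SN2 attack at the O-methyl group (the tetronate anion is a good leaving group), freeing the tetronic acid without strong acid or base.

Step 23
Reactants: 32 tert-butyl (2R)-3-[(5R)-4-hydroxy-5-methyl-2-oxo-2,5-dihydrofuran-3-yl]-2-methyl-2-({(6R)-1,1,7,9-tetramethyl-3-oxo-9-[(triethylsilyl)oxy]-2-oxaspiro[5.5]undeca-4,7-dien-8-yl}methyl)but-3-enoate
Product: 33 penicianstinoid C tert-butyl ester
Conditions: TfOH (10 mol%), CH2Cl2, −40 °C
Reagents that add atoms: none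
Why: Acid ionises the tertiary allylic silyl ether to a cyclohexenyl cation that the tethered tetronic acid enol traps through C3 in a six-membered, chair-like closure of ring A (C-alkylation of a 1,3-dicarbonyl enol by an allylic cation, the termination known from cation–olefin cyclisations); the ring-fusion carbon should be set by attack on the ring B face opposite the pseudoaxial CMe2 arm of the spirolactone, and the ring D spiro carbon by the chair that keeps the methyl of the ester-bearing carbon equatorial and turns the lactone carbonyl of ring D outward, the latter being the less secure of the two.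

Step 24
Reactants: 33 penicianstinoid C tert-butyl ester
Product: 34 penicianstinoid C
Conditions: TFA/CH2Cl2 1:4, 0 °C to rt
Reagents that add atoms: none
Why: Acidolysis of the tert-butyl ester (loss of isobutene) frees the acid without base, which would open the β-keto lactone of ring D or epimerise its O–CH(CH3) carbon.

Compound list

1 | propane-1,3-diol | OCCCO | starting material
2 | 3-[(4-methoxybenzyl)oxy]propan-1-ol | OCCCOCc1ccc(OC)cc1 | intermediate
3 | 3-[(4-methoxybenzyl)oxy]propanal | O=CCCOCc1ccc(OC)cc1 | intermediate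
4 | 5-[(4-methoxybenzyl)oxy]pent-1-en-3-ol (racemic) | C=CC(O)CCOCc1ccc(OC)cc1 | intermediate
5 | 5-[(4-methoxybenzyl)oxy]pent-1-en-3-one | C=CC(=O)CCOCc1ccc(OC)cc1 | intermediate
6 | ethyl 2-acetylpent-4-enoate (racemic) | C=CCC(C(C)=O)C(=O)OCC | starting material
7 | ethyl (2R)-2-acetyl-7-[(4-methoxybenzyl)oxy]-5-oxo-2-(prop-2-en-1-yl)heptanoate (Michael adduct, not isolated) | CC(=O)[C@](C(=O)OCC)(CC=C)CCC(=O)CCOCc1ccc(OC)cc1 | intermediate
8 | ethyl (1R)-3-{[(4-methoxybenzyl)oxy]methyl}-2-methyl-4-oxo-1-(prop-2-en-1-yl)cyclohex-2-ene-1-carboxylate | O=C1C(COCc2ccc(OC)cc2)=C(C)[C@](C(=O)OCC)(CC=C)CC1 | intermediate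
9 | ethyl (1R)-4-hydroxy-3-{[(4-methoxybenzyl)oxy]methyl}-2-methyl-1-(prop-2-en-1-yl)cyclohex-2-ene-1-carboxylate (both C4 epimers) | OC1C(COCc2ccc(OC)cc2)=C(C)[C@](C(=O)OCC)(CC=C)CC1 | intermediate
10 | (4R)-4-(2-hydroxypropan-2-yl)-2-{[(4-methoxybenzyl)oxy]methyl}-3-methyl-4-(prop-2-en-1-yl)cyclohex-2-en-1-ol (both C1 epimers) | OC1C(COCc2ccc(OC)cc2)=C(C)[C@](C(C)(C)O)(CC=C)CC1 | intermediate
11 | (4R)-4-(2-hydroxypropan-2-yl)-2-{[(4-methoxybenzyl)oxy]methyl}-3-methyl-4-(prop-2-en-1-yl)cyclohex-2-en-1-one | O=C1C(COCc2ccc(OC)cc2)=C(C)[C@](C(C)(C)O)(CC=C)CC1 | intermediate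
12 | (4R)-4-(2-hydroxypropan-2-yl)-2-{[(4-methoxybenzyl)oxy]methyl}-3-methyl-4-[(1E)-prop-1-en-1-yl]cyclohex-2-en-1-one | O=C1C(COCc2ccc(OC)cc2)=C(C)[C@](C(C)(C)O)(/C=C/C)CC1 | intermediate
13 | vicinal diol of 12: the propenyl group is replaced by 1,2-dihydroxypropyl (diastereomers at the two new carbinol carbons, quaternary carbon as in 12; not isolated) | O=C1C(COCc2ccc(OC)cc2)=C(C)[C@](C(C)(C)O)(C(O)C(C)O)CC1 | intermediate
14 | (1R)-1-(2-hydroxypropan-2-yl)-3-{[(4-methoxybenzyl)oxy]methyl}-2-methyl-4-oxocyclohex-2-ene-1-carbaldehyde | O=C1C(COCc2ccc(OC)cc2)=C(C)[C@](C(C)(C)O)(C=O)CC1 | intermediate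
15 | (triphenylphosphoranylidene)ketene | O=C=C=P(c1ccccc1)(c1ccccc1)c1ccccc1 | starting material
16 | 2-[(1R)-1-formyl-3-{[(4-methoxybenzyl)oxy]methyl}-2-methyl-4-oxocyclohex-2-en-1-yl]propan-2-yl (triphenylphosphoranylidene)acetate (ester ylide, not isolated) | O=C1C(COCc2ccc(OC)cc2)=C(C)[C@](C(C)(C)OC(=O)C=P(c2ccccc2)(c2ccccc2)c2ccccc2)(C=O)CC1 | intermediate
17 | (6R)-8-{[(4-methoxybenzyl)oxy]methyl}-1,1,7-trimethyl-2-oxaspiro[5.5]undeca-4,7-diene-3,9-dione | O=C1C(COCc2ccc(OC)cc2)=C(C)[C@]3(C=CC(=O)OC3(C)C)CC1 | intermediate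
18 | (6R)-9-hydroxy-8-{[(4-methoxybenzyl)oxy]methyl}-1,1,7,9-tetramethyl-2-oxaspiro[5.5]undeca-4,7-dien-3-one (both C9 epimers) | CC1(O)C(COCc2ccc(OC)cc2)=C(C)[C@]3(C=CC(=O)OC3(C)C)CC1 | intermediate
19 | (6R)-8-{[(4-methoxybenzyl)oxy]methyl}-1,1,7,9-tetramethyl-9-[(triethylsilyl)oxy]-2-oxaspiro[5.5]undeca-4,7-dien-3-one (both C9 epimers, as are 20 to 32) | CC[Si](CC)(CC)OC1(C)C(COCc2ccc(OC)cc2)=C(C)[C@]3(C=CC(=O)OC3(C)C)CC1 | intermediate
20 | (6R)-8-(hydroxymethyl)-1,1,7,9-tetramethyl-9-[(triethylsilyl)oxy]-2-oxaspiro[5.5]undeca-4,7-dien-3-one | CC[Si](CC)(CC)OC1(C)C(CO)=C(C)[C@]2(C=CC(=O)OC2(C)C)CC1 | intermediate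
21 | (6R)-8-(bromomethyl)-1,1,7,9-tetramethyl-9-[(triethylsilyl)oxy]-2-oxaspiro[5.5]undeca-4,7-dien-3-one | CC[Si](CC)(CC)OC1(C)C(CBr)=C(C)[C@]2(C=CC(=O)OC2(C)C)CC1 | intermediate
22 | tert-butyl 2-methyl-3-oxobutanoate (racemic) | CC(=O)C(C)C(=O)OC(C)(C)C | starting material
23 | tert-butyl (2R)-2-methyl-3-oxo-2-({(6R)-1,1,7,9-tetramethyl-3-oxo-9-[(triethylsilyl)oxy]-2-oxaspiro[5.5]undeca-4,7-dien-8-yl}methyl)butanoate | CC(=O)[C@](C)(C(=O)OC(C)(C)C)CC1=C(C)[C@]2(C=CC(=O)OC2(C)C)CCC1(C)O[Si](CC)(CC)CC | intermediate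
24 | potassium enolate of 23 at the acetyl group (not isolated) | [K+].C=C([O-])[C@](C)(C(=O)OC(C)(C)C)CC1=C(C)[C@]2(C=CC(=O)OC2(C)C)CCC1(C)O[Si](CC)(CC)CC | intermediate
25 | tert-butyl (2R)-2-methyl-2-({(6R)-1,1,7,9-tetramethyl-3-oxo-9-[(triethylsilyl)oxy]-2-oxaspiro[5.5]undeca-4,7-dien-8-yl}methyl)-3-{[(trifluoromethyl)sulfonyl]oxy}but-3-enoate | C=C(OS(=O)(=O)C(F)(F)F)[C@](C)(C(=O)OC(C)(C)C)CC1=C(C)[C@]2(C=CC(=O)OC2(C)C)CCC1(C)O[Si](CC)(CC)CC | intermediate
26 | methyl (R)-lactate | C[C@@H](O)C(=O)OC | starting material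
27 | methyl (2R)-2-{[(triphenylphosphoranylidene)acetyl]oxy}propanoate (lactate ester ylide, not isolated) | C[C@@H](OC(=O)C=P(c1ccccc1)(c1ccccc1)c1ccccc1)C(=O)OC | intermediate
28 | (5R)-4-methoxy-5-methylfuran-2(5H)-one | C[C@H]1OC(=O)C=C1OC | intermediate
29 | (5R)-3-bromo-4-methoxy-5-methylfuran-2(5H)-one | C[C@H]1OC(=O)C(Br)=C1OC | intermediate
30 | (5R)-4-methoxy-5-methyl-3-(trimethylstannyl)furan-2(5H)-one | C[C@H]1OC(=O)C([Sn](C)(C)C)=C1OC | intermediate
31 | tert-butyl (2R)-3-[(5R)-4-methoxy-5-methyl-2-oxo-2,5-dihydrofuran-3-yl]-2-methyl-2-({(6R)-1,1,7,9-tetramethyl-3-oxo-9-[(triethylsilyl)oxy]-2-oxaspiro[5.5]undeca-4,7-dien-8-yl}methyl)but-3-enoate | C=C(C1=C(OC)[C@@H](C)OC1=O)[C@](C)(C(=O)OC(C)(C)C)CC2=C(C)[C@]3(C=CC(=O)OC3(C)C)CCC2(C)O[Si](CC)(CC)CC | intermediate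
32 | tert-butyl (2R)-3-[(5R)-4-hydroxy-5-methyl-2-oxo-2,5-dihydrofuran-3-yl]-2-methyl-2-({(6R)-1,1,7,9-tetramethyl-3-oxo-9-[(triethylsilyl)oxy]-2-oxaspiro[5.5]undeca-4,7-dien-8-yl}methyl)but-3-enoate | C=C(C1=C(O)[C@@H](C)OC1=O)[C@](C)(C(=O)OC(C)(C)C)CC2=C(C)[C@]3(C=CC(=O)OC3(C)C)CCC2(C)O[Si](CC)(CC)CC | intermediate
33 | penicianstinoid C tert-butyl ester: ring A C(CH3)(CO2tBu) carbon (R), ring C spiro carbon (R), ring-fusion C(CH3) carbon (S), ring D spiro carbon (S), O–CH(CH3) carbon (R) | C=C1[C@](C)(C(=O)OC(C)(C)C)CC2=C(C)[C@]3(C=CC(=O)OC3(C)C)CC[C@]2(C)[C@@]12C(=O)O[C@H](C)C2=O | intermediate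
34 | penicianstinoid C: ring A C(CH3)(CO2H) carbon (R), ring C spiro carbon (R), ring-fusion C(CH3) carbon (S), ring D spiro carbon (S), O–CH(CH3) carbon (R) | C=C1[C@](C)(C(=O)O)CC2=C(C)[C@]3(C=CC(=O)OC3(C)C)CC[C@]2(C)[C@@]12C(=O)O[C@H](C)C2=O | target

Total step count: 24.
Longest linear sequence: 21 steps (steps 1 to 17 and 21 to 24, from propane-1,3-diol); the stannane branch (steps 18 to 20) joins at step 21.

Steps most likely to fail

Step 11. Addition of the hindered tertiary carbinol to the ylide may be slow, so that base-induced retro-aldol fragmentation of the β-hydroxy aldehyde (loss of acetone, the carbanion being stabilised by the formyl group and, through the double bond, by the ring ketone) overtakes the acylation. The fallback makes the two bonds one after the other. Setting out from 14, esterification with (diethoxyphosphoryl)acetic acid (DCC, DMAP, CH2Cl2, 0 °C) should give 2-[(1R)-1-formyl-3-{[(4-methoxybenzyl)oxy]methyl}-2-methyl-4-oxocyclohex-2-en-1-yl]propan-2-yl (diethoxyphosphoryl)acetate F1, which has no free hydroxyl and can no longer fragment. Intramolecular Horner–Wadsworth–Emmons olefination (LiCl, iPr2NEt, MeCN, rt) would then close the lactone and return to 17.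

Step 23. Facial selectivity on the tetronic acid may be poor or reversed, because the natural ring D spiro centre requires the new C–C bond to form on the face of ring D that carries the C5 methyl; proton loss from the cation to a diene and capture of the cation by the ester carbonyl may also intervene. The fallback uses the C5 centre as a matched control element that is corrected afterwards. It sets out from 25, 15 and commercial methyl (S)-lactate (C[C@H](O)C(=O)OC). The lactate and 15 should give methyl (2S)-2-{[(triphenylphosphoranylidene)acetyl]oxy}propanoate F2 and from it (5S)-4-methoxy-5-methylfuran-2(5H)-one F3. Bromination and stannylation as in steps 19 and 20 would give (5S)-3-bromo-4-methoxy-5-methylfuran-2(5H)-one F4 and (5S)-4-methoxy-5-methyl-3-(trimethylstannyl)furan-2(5H)-one F5. Stille coupling with 25 as in step 21 would give the (5S) epimer of coupling product 31 F6, LiCl demethylation the (5S) epimer of tetronic acid 32 F7, and acid closure, now with the methyl on the ring D face turned away from the cation, the O–CH(CH3) epimer of ester 33 F8. Deprotonation of F8 at that carbon (LiN(SiMe3)2, THF, −78 °C) and protonation of the enolate from the face opposite the ring-fusion carbon (2,6-di-tert-butylphenol) would invert the centre and return to 33.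

Step 16. The ammonium catalyst may exert only weak control over the enolate face of this acyclic keto ester, giving a mixture at the new quaternary carbon, and hydroxide may attack the lactone or the bromide. The fallback binds the chiral controller covalently. Setting out from 22, condensation with valine tert-butyl ester (one enantiomer, chosen with the donor additive below so that the pair delivers the (2R) centre of 23; benzene, cat. acid, azeotropic removal of water) should give tert-butyl (2Z)-3-[(1-tert-butoxy-3-methyl-1-oxobutan-2-yl)amino]-2-methylbut-2-enoate F9. Deprotonation with LiN(iPr)2 in toluene at −78 °C and alkylation with 21 (the donor additive, THF or HMPA, selects the chelate and hence the enolate face) would give tert-butyl (2R)-3-[(1-tert-butoxy-3-methyl-1-oxobutan-2-yl)imino]-2-methyl-2-({(6R)-1,1,7,9-tetramethyl-3-oxo-9-[(triethylsilyl)oxy]-2-oxaspiro[5.5]undeca-4,7-dien-8-yl}methyl)butanoate F10. Hydrolysis of the imine in buffered aqueous AcOH would release the auxiliary and return to 23.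

Further compounds

F1 | step 11 | 2-[(1R)-1-formyl-3-{[(4-methoxybenzyl)oxy]methyl}-2-methyl-4-oxocyclohex-2-en-1-yl]propan-2-yl (diethoxyphosphoryl)acetate | O=C1C(COCc2ccc(OC)cc2)=C(C)[C@](C(C)(C)OC(=O)CP(=O)(OCC)OCC)(C=O)CC1
F2 | step 23 | methyl (2S)-2-{[(triphenylphosphoranylidene)acetyl]oxy}propanoate | C[C@H](OC(=O)C=P(c1ccccc1)(c1ccccc1)c1ccccc1)C(=O)OC
F3 | step 23 | (5S)-4-methoxy-5-methylfuran-2(5H)-one | C[C@@H]1OC(=O)C=C1OC
F4 | step 23 | (5S)-3-bromo-4-methoxy-5-methylfuran-2(5H)-one | C[C@@H]1OC(=O)C(Br)=C1OC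
F5 | step 23 | (5S)-4-methoxy-5-methyl-3-(trimethylstannyl)furan-2(5H)-one | C[C@@H]1OC(=O)C([Sn](C)(C)C)=C1OC
F6 | step 23 | (5S) epimer of coupling product 31: tert-butyl (2R)-3-[(5S)-4-methoxy-5-methyl-2-oxo-2,5-dihydrofuran-3-yl]-2-methyl-2-({(6R)-1,1,7,9-tetramethyl-3-oxo-9-[(triethylsilyl)oxy]-2-oxaspiro[5.5]undeca-4,7-dien-8-yl}methyl)but-3-enoate | C=C(C1=C(OC)[C@H](C)OC1=O)[C@](C)(C(=O)OC(C)(C)C)CC2=C(C)[C@]3(C=CC(=O)OC3(C)C)CCC2(C)O[Si](CC)(CC)CC
F7 | step 23 | (5S) epimer of tetronic acid 32: tert-butyl (2R)-3-[(5S)-4-hydroxy-5-methyl-2-oxo-2,5-dihydrofuran-3-yl]-2-methyl-2-({(6R)-1,1,7,9-tetramethyl-3-oxo-9-[(triethylsilyl)oxy]-2-oxaspiro[5.5]undeca-4,7-dien-8-yl}methyl)but-3-enoate | C=C(C1=C(O)[C@H](C)OC1=O)[C@](C)(C(=O)OC(C)(C)C)CC2=C(C)[C@]3(C=CC(=O)OC3(C)C)CCC2(C)O[Si](CC)(CC)CC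
F8 | step 23 | O–CH(CH3) epimer of ester 33 (that carbon S, all other centres as in 33) | C=C1[C@](C)(C(=O)OC(C)(C)C)CC2=C(C)[C@]3(C=CC(=O)OC3(C)C)CC[C@]2(C)[C@@]12C(=O)O[C@@H](C)C2=O
F9 | step 16 | tert-butyl (2Z)-3-[(1-tert-butoxy-3-methyl-1-oxobutan-2-yl)amino]-2-methylbut-2-enoate (one enantiomer; valine stereochemistry not shown here or in F10) | C/C(NC(C(C)C)C(=O)OC(C)(C)C)=C(\C)C(=O)OC(C)(C)C
F10 | step 16 | tert-butyl (2R)-3-[(1-tert-butoxy-3-methyl-1-oxobutan-2-yl)imino]-2-methyl-2-({(6R)-1,1,7,9-tetramethyl-3-oxo-9-[(triethylsilyl)oxy]-2-oxaspiro[5.5]undeca-4,7-dien-8-yl}methyl)butanoate | CC(=NC(C(C)C)C(=O)OC(C)(C)C)[C@](C)(C(=O)OC(C)(C)C)CC1=C(C)[C@]2(C=CC(=O)OC2(C)C)CCC1(C)O[Si](CC)(CC)CC
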